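**Plan**

- Feature and main cut: ring B (C5–C10) carries the tetrasubstituted C8=C9 alkene between C7 and the quaternary C10. That cyclohexene is read as the adduct of a C7=C8–C9=C10 diene with a C5=C6 dienophile already linked through C1–C4, so one intramolecular Diels–Alder reaction of an acyclic trienal forms C5–C10 and C6–C7 and closes rings A and B together.
- Further cuts, target backwards: C13–CH3 and C11–C12 of the acid chain (enol phosphate/cuprate; acetoacetate dianion on a C11 allylic bromide); C4–homoprenyl (ester enolate alkylation), with the C4 methyl traced to an axial ester; the C6 formyl activator (decarbonylation); then, before the cycloaddition, C5–C4 (acrolein Michael addition), C3–C4 (malonate alkylation), C8–C9 (Suzuki–Miyaura) and C10–CH3 (ynoate carbocupration).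
- Forward order: stereodefined acyclic diene → malonate → enal → rings A and B in one step → C6 stripped → C4 quaternary centre completed → C9 chain grown to the (E)-3-methylpentenoic acid.
- Stereochemistry: C5 and C10 come from a chiral imidazolidinone catalyst and the endo, trans-fusing transition state. C4 comes from equatorial alkylation of the ester enolate, away from the axial C10 methyl. The 13E alkene comes from a (Z)-enol phosphate displaced with retention, and the diene geometry from syn carbocupration.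

Key step: step 9

Remark: terpenoid numbering is used (ring A: C1–C5, C10; ring B: C5–C10; chain C11–C15 on C9; α = face of C5–H, β = face of the C10 methyl); the facial sense of the cycloaddition is assigned from the accepted shielding model of the imidazolidinone, and the mirror-image catalyst is equally available should the sense prove opposite.

**Route**

Step 1
Reactants: 1 5-chloropent-1-yne
Product: 3 methyl 6-chlorohex-2-ynoate, via lithium acetylide 2 (not isolated)
Conditions: n-BuLi, THF, −78 °C; then ClCO2Me, −78 → 0 °C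
Reagents that add atoms: methyl chloroformate, COC(=O)Cl
Why: Deprotonation of the terminal alkyne and C-acylation of the acetylide with a chloroformate is a standard ynoate synthesis, and the primary chloride is inert to n-BuLi at −78 °C.

Step 2
Reactants: 3 methyl 6-chlorohex-2-ynoate
Product: 5 methyl (2E)-6-chloro-2-iodo-3-methylhex-2-enoate, via vinylcuprate adduct 4 (not isolated)
Conditions: Me2CuLi (MeLi, CuI), THF, −78 °C; then I2, THF, −78 °C
Reagents that add atoms: lithium dimethylcuprate, [Li+].C[Cu-]C; iodine, II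
Why: Syn carbocupration of the ynoate puts methyl on C3 cis to copper, and iodinolysis of the α-cuprio enoate 4 at −78 °C, before it can equilibrate through the allenoate, should proceed with retention and fix the tetrasubstituted alkene with the chloropropyl chain cis to the ester.

Step 3
Reactants: 5 methyl (2E)-6-chloro-2-iodo-3-methylhex-2-enoate; 6 isopropenylboronic acid pinacol ester
Product: 7 methyl (2Z)-6-chloro-3-methyl-2-(prop-1-en-2-yl)hex-2-enoate
Conditions: Pd(dppf)Cl2 (5 mol%), K3PO4, THF/H2O, 60 °C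
Reagents that add atoms: none
Why: Suzuki–Miyaura coupling of an α-iodo enoate with an alkenyl boronate is stereoretentive, so isopropenyl takes the place of iodine and the chain stays trans to the new vinyl group.

Step 4
Reactants: 7 methyl (2Z)-6-chloro-3-methyl-2-(prop-1-en-2-yl)hex-2-enoate
Product: 8 (2Z)-6-chloro-3-methyl-2-(prop-1-en-2-yl)hex-2-en-1-ol
Conditions: DIBAL-H (2.5 equiv), CH2Cl2, −78 °C; Rochelle salt work-up
Reagents that add atoms: none
Why: 1,2-Reduction of the conjugated ester by DIBAL-H should give the allylic alcohol (the future C11–OH) without touching the alkyl chloride or the diene.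

Step 5
Reactants: 8 (2Z)-6-chloro-3-methyl-2-(prop-1-en-2-yl)hex-2-en-1-ol
Product: 9 triisopropyl{[(2Z)-6-chloro-3-methyl-2-(prop-1-en-2-yl)hex-2-en-1-yl]oxy}silane
Conditions: TIPSCl, imidazole, DMF, rt
Reagents that add atoms: chlorotriisopropylsilane, CC(C)[Si](Cl)(C(C)C)C(C)C
Why: Silylation of the primary allylic alcohol gives a TIPS ether, chosen because it should withstand the acidic amine-salt medium of the cycloaddition, hot wet DMSO, LDA and the hydride reagents used later.

Step 6
Reactants: 9 triisopropyl{[(2Z)-6-chloro-3-methyl-2-(prop-1-en-2-yl)hex-2-en-1-yl]oxy}silane; 10 dimethyl malonate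
Product: 13 dimethyl 2-[(4Z)-4,6-dimethyl-5-{[(triisopropylsilyl)oxy]methyl}hepta-4,6-dien-1-yl]malonate, via sodium malonate enolate 11 (not isolated), via primary iodide 12 (not isolated)
Conditions: 10 (3 equiv), NaH, DMF, 0 °C; then 9, NaI (1 equiv), 70 °C
Reagents that add atoms: none
Why: Malonic ester alkylation (SN2) of the primary halide, accelerated by Finkelstein exchange to the iodide in the flask, with excess malonate suppressing dialkylation, forms C3–C4.

Step 7
Reactants: 13 dimethyl 2-[(4Z)-4,6-dimethyl-5-{[(triisopropylsilyl)oxy]methyl}hepta-4,6-dien-1-yl]malonate; 14 acrolein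
Product: 15 dimethyl 2-[(4Z)-4,6-dimethyl-5-{[(triisopropylsilyl)oxy]methyl}hepta-4,6-dien-1-yl]-2-(3-oxopropyl)malonate
Conditions: acrolein (1.5 equiv), DBU (10 mol%), MeCN, 0 °C
Reagents that add atoms: none
Why: Base-catalysed Michael addition of the monosubstituted malonate to acrolein makes C4 quaternary and attaches the three-carbon aldehyde arm (C5, C6, CHO).

Step 8
Reactants: 15 dimethyl 2-[(4Z)-4,6-dimethyl-5-{[(triisopropylsilyl)oxy]methyl}hepta-4,6-dien-1-yl]-2-(3-oxopropyl)malonate
Product: 18 dimethyl 2-[(4Z)-4,6-dimethyl-5-{[(triisopropylsilyl)oxy]methyl}hepta-4,6-dien-1-yl]-2-[(1E)-3-oxoprop-1-en-1-yl]malonate, via α-phenylselanyl aldehyde 16 (not isolated), via selenoxide 17 (not isolated)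
Conditions: N-(phenylseleno)phthalimide, L-prolinamide (5 mol%), CH2Cl2, rt; aqueous wash; then NaIO4, THF/H2O, rt
Reagents that add atoms: none
Why: Enamine-mediated α-selenenylation of the aldehyde, then periodate oxidation and selenoxide syn-elimination toward the only β-hydrogens (on C5), is a standard dehydrogenation to the (E)-enal that runs at room temperature, so the triene is never heated and the amine is washed out before the enal exists.

Step 9
Reactants: 18 dimethyl 2-[(4Z)-4,6-dimethyl-5-{[(triisopropylsilyl)oxy]methyl}hepta-4,6-dien-1-yl]-2-[(1E)-3-oxoprop-1-en-1-yl]malonate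
Product: 21 dimethyl (4aS,8S,8aR)-8-formyl-4a,6-dimethyl-5-{[(triisopropylsilyl)oxy]methyl}-3,4,4a,7,8,8a-hexahydronaphthalene-1,1(2H)-dicarboxylate, via substrate iminium ion 19 (not isolated), via cycloadduct iminium ion 20 (not isolated)
Conditions: (2S,5S)-5-benzyl-2-tert-butyl-3-methylimidazolidin-4-one·TfOH (20 mol%), MeCN/H2O (95:5), 0 °C → rt
Reagents that add atoms: water, O
Why: The secondary amine condenses with the enal to the E-configured iminium ion 19, whose lowered LUMO engages the tethered diene in a concerted, asynchronous [4+2] cycloaddition in which C5–C10 runs ahead of C6–C7, and hydrolysis of the adduct iminium 20 returns the catalyst. The closest known reaction type is the imidazolidinone-catalysed type 1 intramolecular Diels–Alder reaction of undeca-2,8,10-trienals to trans-fused octalins, from which this case differs by the fully substituted diene terminus C10, so slower closure has to be expected. Ring A closes as the six-membered tether ring through the C5–C10 bond with the C1–C4 chain in a chair-like arrangement, and ring B is the new cyclohexene made by both bonds, which leaves the C8=C9 alkene where the target has it. The absolute configuration at C5 (and at the transient centre C6) is set by the catalyst, whose benzyl and tert-butyl groups cover one face of the iminium π system so that the diene adds to the other; C10 follows from C5 through the endo transition state with the tether on the outside of the diene (trans fusion, C10 methyl anti to C5–H), and C6 follows from the (E)-enal geometry in the suprafacial addition. The step needs endo over exo closure and the catalysed over the thermal pathway: the (4Z)-diene geometry fixed in steps 2 and 3 keeps the tether outside, the geminal diester at C4 favours the coiled reactive conformer, leaves no γ-hydrogen for dienamine formation and keeps C4 achiral, and the low temperature suppresses uncatalysed background.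

Step 10
Reactants: 21 dimethyl (4aS,8S,8aR)-8-formyl-4a,6-dimethyl-5-{[(triisopropylsilyl)oxy]methyl}-3,4,4a,7,8,8a-hexahydronaphthalene-1,1(2H)-dicarboxylate
Product: 22 dimethyl (4aS,8aR)-4a,6-dimethyl-5-{[(triisopropylsilyl)oxy]methyl}-3,4,4a,7,8,8a-hexahydronaphthalene-1,1(2H)-dicarboxylate
Conditions: RhCl(PPh3)3 (1.1 equiv), PhCN, 130 °C
Reagents that add atoms: none
Why: Tsuji–Wilkinson decarbonylation (formyl C–H oxidative addition, CO extrusion, C–H reductive elimination) removes the activating group from C6 under neutral conditions, which also avoids base-induced retro-Michael loss of the malonate, and leaves C5 and C10 untouched.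

Step 11
Reactants: 22 dimethyl (4aS,8aR)-4a,6-dimethyl-5-{[(triisopropylsilyl)oxy]methyl}-3,4,4a,7,8,8a-hexahydronaphthalene-1,1(2H)-dicarboxylate
Product: 23 methyl (4aS,8aS)-4a,6-dimethyl-5-{[(triisopropylsilyl)oxy]methyl}-1,2,3,4,4a,7,8,8a-octahydronaphthalene-1-carboxylate (C1 epimer mixture)
Conditions: LiCl (3 equiv), H2O (2 equiv), DMSO, 160 °C
Reagents that add atoms: none
Why: Krapcho dealkoxycarbonylation (chloride SN2 at an ester methyl, then loss of CO2) removes one ester of the geminal pair, and the C4 configuration of the product is irrelevant because the next step passes through the planar enolate.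

Step 12
Reactants: 23 methyl (4aS,8aS)-4a,6-dimethyl-5-{[(triisopropylsilyl)oxy]methyl}-1,2,3,4,4a,7,8,8a-octahydronaphthalene-1-carboxylate; 24 5-bromo-2-methylpent-2-ene
Product: 26 methyl (1R,4aS,8aR)-4a,6-dimethyl-1-(4-methylpent-3-en-1-yl)-5-{[(triisopropylsilyl)oxy]methyl}-1,2,3,4,4a,7,8,8a-octahydronaphthalene-1-carboxylate, via lithium ester enolate 25 (not isolated)
Conditions: LDA, THF, −78 → 0 °C; then DMPU, 24, −78 °C → rt
Reagents that add atoms: none
Why: Alkylation of the exocyclic ester enolate by the primary bromide (SN2) should occur on the α face along an equatorial trajectory because the β face is screened by the axial C10 methyl, which sets C4 with homoprenyl equatorial (α) and the ester axial (β).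

Step 13
Reactants: 26 methyl (1R,4aS,8aR)-4a,6-dimethyl-1-(4-methylpent-3-en-1-yl)-5-{[(triisopropylsilyl)oxy]methyl}-1,2,3,4,4a,7,8,8a-octahydronaphthalene-1-carboxylate
Product: 27 [(1R,4aS,8aR)-4a,6-dimethyl-1-(4-methylpent-3-en-1-yl)-5-{[(triisopropylsilyl)oxy]methyl}-1,2,3,4,4a,7,8,8a-octahydronaphthalen-1-yl]methanol
Conditions: LiAlH4, THF, 0 °C → reflux
Reagents that add atoms: none
Why: Hydride reduction of the hindered axial ester to the neopentyl primary alcohol is routine with LiAlH4, which leaves the TIPS ether and the isolated alkenes alone.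

Step 14
Reactants: 27 [(1R,4aS,8aR)-4a,6-dimethyl-1-(4-methylpent-3-en-1-yl)-5-{[(triisopropylsilyl)oxy]methyl}-1,2,3,4,4a,7,8,8a-octahydronaphthalen-1-yl]methanol
Product: 28 [(1R,4aS,8aR)-4a,6-dimethyl-1-(4-methylpent-3-en-1-yl)-5-{[(triisopropylsilyl)oxy]methyl}-1,2,3,4,4a,7,8,8a-octahydronaphthalen-1-yl]methyl methanesulfonate
Conditions: MsCl, Et3N, CH2Cl2, 0 °C
Reagents that add atoms: methanesulfonyl chloride, CS(=O)(=O)Cl
Why: Mesylation through the sulfene is insensitive to the neopentyl environment of the alcohol.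

Step 15
Reactants: 28 [(1R,4aS,8aR)-4a,6-dimethyl-1-(4-methylpent-3-en-1-yl)-5-{[(triisopropylsilyl)oxy]methyl}-1,2,3,4,4a,7,8,8a-octahydronaphthalen-1-yl]methyl methanesulfonate
Product: 29 triisopropyl{[(4aS,5S,8aS)-2,5,8a-trimethyl-5-(4-methylpent-3-en-1-yl)-3,4,4a,5,6,7,8,8a-octahydronaphthalen-1-yl]methoxy}silane
Conditions: LiEt3BH (5 equiv), THF, reflux
Reagents that add atoms: none
Why: SN2 hydride displacement of the neopentyl mesylate by lithium triethylborohydride, the usual reagent for hindered sulfonates, should turn the axial CH2OMs into the C4 methyl without radical or cationic intermediates that could cyclise onto the homoprenyl alkene.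

Step 16
Reactants: 29 triisopropyl{[(4aS,5S,8aS)-2,5,8a-trimethyl-5-(4-methylpent-3-en-1-yl)-3,4,4a,5,6,7,8,8a-octahydronaphthalen-1-yl]methoxy}silane
Product: 30 [(4aS,5S,8aS)-2,5,8a-trimethyl-5-(4-methylpent-3-en-1-yl)-3,4,4a,5,6,7,8,8a-octahydronaphthalen-1-yl]methanol
Conditions: TBAF, THF, rt
Reagents that add atoms: none
Why: Fluoride cleavage of the silyl ether frees the C11 allylic alcohol.

Step 17
Reactants: 30 [(4aS,5S,8aS)-2,5,8a-trimethyl-5-(4-methylpent-3-en-1-yl)-3,4,4a,5,6,7,8,8a-octahydronaphthalen-1-yl]methanol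
Product: 31 (4aS,5S,8aS)-1-(bromomethyl)-2,5,8a-trimethyl-5-(4-methylpent-3-en-1-yl)-3,4,4a,5,6,7,8,8a-octahydronaphthalene
Conditions: CBr4, PPh3, CH2Cl2, 0 °C; used crude
Reagents that add atoms: carbon tetrabromide, BrC(Br)(Br)Br
Why: Appel bromination under neutral conditions should give the primary allylic bromide without acid that could attack the trisubstituted alkene.

Step 18
Reactants: 31 (4aS,5S,8aS)-1-(bromomethyl)-2,5,8a-trimethyl-5-(4-methylpent-3-en-1-yl)-3,4,4a,5,6,7,8,8a-octahydronaphthalene; 32 methyl acetoacetate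
Product: 34 methyl 3-oxo-5-[(4aS,5S,8aS)-2,5,8a-trimethyl-5-(4-methylpent-3-en-1-yl)-3,4,4a,5,6,7,8,8a-octahydronaphthalen-1-yl]pentanoate, via acetoacetate dianion 33 (not isolated)
Conditions: 32 (2 equiv), NaH then n-BuLi, THF, 0 °C; then 31, 0 °C → rt
Reagents that add atoms: none
Why: γ-Alkylation of the acetoacetate dianion at its more reactive terminal carbon by the allylic bromide (SN2 at the primary carbon) forms C11–C12 and brings in C12–C15.

Step 19
Reactants: 34 methyl 3-oxo-5-[(4aS,5S,8aS)-2,5,8a-trimethyl-5-(4-methylpent-3-en-1-yl)-3,4,4a,5,6,7,8,8a-octahydronaphthalen-1-yl]pentanoate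
Product: 36 methyl (2Z)-3-[(diethoxyphosphoryl)oxy]-5-[(4aS,5S,8aS)-2,5,8a-trimethyl-5-(4-methylpent-3-en-1-yl)-3,4,4a,5,6,7,8,8a-octahydronaphthalen-1-yl]pent-2-enoate, via sodium enolate 35 (not isolated)
Conditions: NaH, Et2O, 0 °C; then ClP(O)(OEt)2
Reagents that add atoms: diethyl chlorophosphate, CCOP(=O)(Cl)OCC
Why: O-Phosphorylation of the chelated sodium enolate of the β-keto ester in ether should give the (Z)-enol phosphate selectively.

Step 20
Reactants: 36 methyl (2Z)-3-[(diethoxyphosphoryl)oxy]-5-[(4aS,5S,8aS)-2,5,8a-trimethyl-5-(4-methylpent-3-en-1-yl)-3,4,4a,5,6,7,8,8a-octahydronaphthalen-1-yl]pent-2-enoate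
Product: 37 methyl (2E)-3-methyl-5-[(4aS,5S,8aS)-2,5,8a-trimethyl-5-(4-methylpent-3-en-1-yl)-3,4,4a,5,6,7,8,8a-octahydronaphthalen-1-yl]pent-2-enoate
Conditions: Me2CuLi (MeLi, CuI), Et2O, −78 → −45 °C
Reagents that add atoms: lithium dimethylcuprate, [Li+].C[Cu-]C
Why: Cuprate addition–elimination on the enol phosphate proceeds with retention, so methyl ends up cis to the ester and the chain trans, which is the (E)-3-methyl enoate.

Step 21
Reactants: 37 methyl (2E)-3-methyl-5-[(4aS,5S,8aS)-2,5,8a-trimethyl-5-(4-methylpent-3-en-1-yl)-3,4,4a,5,6,7,8,8a-octahydronaphthalen-1-yl]pent-2-enoate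
Product: 38 (2E)-3-methyl-5-[(4aS,5S,8aS)-2,5,8a-trimethyl-5-(4-methylpent-3-en-1-yl)-3,4,4a,5,6,7,8,8a-octahydronaphthalen-1-yl]pent-2-enoic acid
Conditions: LiOH, THF/MeOH/H2O, 50 °C; then 1 M HCl
Reagents that add atoms: lithium hydroxide, [Li+].[OH-]
Why: Saponification of the methyl ester should give the acid without change of the alkene geometry or of any stereocentre.

**Compound list**

1 | 5-chloropent-1-yne | C#CCCCCl | starting material
2 | lithium 5-chloropent-1-yn-1-ide | [Li]C#CCCCCl | intermediate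
3 | methyl 6-chlorohex-2-ynoate | COC(=O)C#CCCCCl | intermediate
4 | lithium methyl[(1E)-5-chloro-1-(methoxycarbonyl)-2-methylpent-1-en-1-yl]cuprate | ClCCC/C(C)=C(/[Cu-]C)C(=O)OC.[Li+] | intermediate
5 | methyl (2E)-6-chloro-2-iodo-3-methylhex-2-enoate | ClCCC/C(C)=C(/I)C(=O)OC | intermediate
6 | isopropenylboronic acid pinacol ester | CC(=C)B1OC(C)(C)C(C)(C)O1 | starting material
7 | methyl (2Z)-6-chloro-3-methyl-2-(prop-1-en-2-yl)hex-2-enoate | ClCCC/C(C)=C(/C(C)=C)C(=O)OC | intermediate
8 | (2Z)-6-chloro-3-methyl-2-(prop-1-en-2-yl)hex-2-en-1-ol | ClCCC/C(C)=C(/C(C)=C)CO | intermediate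
9 | triisopropyl{[(2Z)-6-chloro-3-methyl-2-(prop-1-en-2-yl)hex-2-en-1-yl]oxy}silane | ClCCC/C(C)=C(/C(C)=C)CO[Si](C(C)C)(C(C)C)C(C)C | intermediate
10 | dimethyl malonate | COC(=O)CC(=O)OC | starting material
11 | sodium enolate of dimethyl malonate | COC(=O)[CH-]C(=O)OC.[Na+] | intermediate
12 | triisopropyl{[(2Z)-6-iodo-3-methyl-2-(prop-1-en-2-yl)hex-2-en-1-yl]oxy}silane | ICCC/C(C)=C(/C(C)=C)CO[Si](C(C)C)(C(C)C)C(C)C | intermediate
13 | dimethyl 2-[(4Z)-4,6-dimethyl-5-{[(triisopropylsilyl)oxy]methyl}hepta-4,6-dien-1-yl]malonate | COC(=O)C(C(=O)OC)CCC/C(C)=C(/C(C)=C)CO[Si](C(C)C)(C(C)C)C(C)C | intermediate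
14 | acrolein | C=CC=O | starting material
15 | dimethyl 2-[(4Z)-4,6-dimethyl-5-{[(triisopropylsilyl)oxy]methyl}hepta-4,6-dien-1-yl]-2-(3-oxopropyl)malonate | O=CCCC(C(=O)OC)(C(=O)OC)CCC/C(C)=C(/C(C)=C)CO[Si](C(C)C)(C(C)C)C(C)C | intermediate
16 | dimethyl 2-[(4Z)-4,6-dimethyl-5-{[(triisopropylsilyl)oxy]methyl}hepta-4,6-dien-1-yl]-2-[3-oxo-2-(phenylselanyl)propyl]malonate (configuration at the selenium-bearing carbon of no consequence) | O=CC([Se]c1ccccc1)CC(C(=O)OC)(C(=O)OC)CCC/C(C)=C(/C(C)=C)CO[Si](C(C)C)(C(C)C)C(C)C | intermediate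
17 | selenoxide of 16 (diastereomer mixture) | O=CC([Se](=O)c1ccccc1)CC(C(=O)OC)(C(=O)OC)CCC/C(C)=C(/C(C)=C)CO[Si](C(C)C)(C(C)C)C(C)C | intermediate
18 | dimethyl 2-[(4Z)-4,6-dimethyl-5-{[(triisopropylsilyl)oxy]methyl}hepta-4,6-dien-1-yl]-2-[(1E)-3-oxoprop-1-en-1-yl]malonate | O=C/C=C/C(C(=O)OC)(C(=O)OC)CCC/C(C)=C(/C(C)=C)CO[Si](C(C)C)(C(C)C)C(C)C | intermediate
19 | E-iminium triflate of 18 with (2S,5S)-5-benzyl-2-tert-butyl-3-methylimidazolidin-4-one | C=C(C)/C(CO[Si](C(C)C)(C(C)C)C(C)C)=C(C)/CCCC(C(=O)OC)(C(=O)OC)/C=C/C=[N+]1\[C@@H](Cc2ccccc2)C(=O)N(C)[C@H]1C(C)(C)C.[O-]S(=O)(=O)C(F)(F)F | intermediate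
20 | iminium triflate of cycloadduct 21 with the same amine | COC(=O)C1(C(=O)OC)CCC[C@]2(C)C(CO[Si](C(C)C)(C(C)C)C(C)C)=C(C)C[C@H](/C=[N+]3\[C@@H](Cc4ccccc4)C(=O)N(C)[C@H]3C(C)(C)C)[C@@H]12.[O-]S(=O)(=O)C(F)(F)F | intermediate
21 | dimethyl (4aS,8S,8aR)-8-formyl-4a,6-dimethyl-5-{[(triisopropylsilyl)oxy]methyl}-3,4,4a,7,8,8a-hexahydronaphthalene-1,1(2H)-dicarboxylate (trans-fused; 10β-methyl, 5α-H, 6α-CHO) | COC(=O)C1(C(=O)OC)CCC[C@]2(C)C(CO[Si](C(C)C)(C(C)C)C(C)C)=C(C)C[C@H](C=O)[C@@H]12 | intermediate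
22 | dimethyl (4aS,8aR)-4a,6-dimethyl-5-{[(triisopropylsilyl)oxy]methyl}-3,4,4a,7,8,8a-hexahydronaphthalene-1,1(2H)-dicarboxylate | COC(=O)C1(C(=O)OC)CCC[C@]2(C)C(CO[Si](C(C)C)(C(C)C)C(C)C)=C(C)CC[C@@H]12 | intermediate
23 | methyl (4aS,8aS)-4a,6-dimethyl-5-{[(triisopropylsilyl)oxy]methyl}-1,2,3,4,4a,7,8,8a-octahydronaphthalene-1-carboxylate (C1 epimer mixture; both converge on enolate 25) | COC(=O)C1CCC[C@]2(C)C(CO[Si](C(C)C)(C(C)C)C(C)C)=C(C)CC[C@@H]12 | intermediate
24 | 5-bromo-2-methylpent-2-ene | CC(C)=CCCBr | starting material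
25 | lithium enolate of 23 (enolate geometry of no consequence) | [Li]OC(OC)=C1CCC[C@]2(C)C(CO[Si](C(C)C)(C(C)C)C(C)C)=C(C)CC[C@@H]12 | intermediate
26 | methyl (1R,4aS,8aR)-4a,6-dimethyl-1-(4-methylpent-3-en-1-yl)-5-{[(triisopropylsilyl)oxy]methyl}-1,2,3,4,4a,7,8,8a-octahydronaphthalene-1-carboxylate (4α-homoprenyl, 4β-ester) | CC(C)=CCC[C@]1(C(=O)OC)CCC[C@]2(C)C(CO[Si](C(C)C)(C(C)C)C(C)C)=C(C)CC[C@@H]12 | intermediate
27 | [(1R,4aS,8aR)-4a,6-dimethyl-1-(4-methylpent-3-en-1-yl)-5-{[(triisopropylsilyl)oxy]methyl}-1,2,3,4,4a,7,8,8a-octahydronaphthalen-1-yl]methanol | CC(C)=CCC[C@]1(CO)CCC[C@]2(C)C(CO[Si](C(C)C)(C(C)C)C(C)C)=C(C)CC[C@@H]12 | intermediate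
28 | methanesulfonate of 27 | CC(C)=CCC[C@]1(COS(C)(=O)=O)CCC[C@]2(C)C(CO[Si](C(C)C)(C(C)C)C(C)C)=C(C)CC[C@@H]12 | intermediate
29 | triisopropyl{[(4aS,5S,8aS)-2,5,8a-trimethyl-5-(4-methylpent-3-en-1-yl)-3,4,4a,5,6,7,8,8a-octahydronaphthalen-1-yl]methoxy}silane | CC(C)=CCC[C@]1(C)CCC[C@]2(C)C(CO[Si](C(C)C)(C(C)C)C(C)C)=C(C)CC[C@@H]12 | intermediate
30 | [(4aS,5S,8aS)-2,5,8a-trimethyl-5-(4-methylpent-3-en-1-yl)-3,4,4a,5,6,7,8,8a-octahydronaphthalen-1-yl]methanol | CC(C)=CCC[C@]1(C)CCC[C@]2(C)C(CO)=C(C)CC[C@@H]12 | intermediate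
31 | (4aS,5S,8aS)-1-(bromomethyl)-2,5,8a-trimethyl-5-(4-methylpent-3-en-1-yl)-3,4,4a,5,6,7,8,8a-octahydronaphthalene | CC(C)=CCC[C@]1(C)CCC[C@]2(C)C(CBr)=C(C)CC[C@@H]12 | intermediate
32 | methyl acetoacetate | CC(=O)CC(=O)OC | starting material
33 | sodium lithium dianion of methyl acetoacetate | [CH2-]C(=O)[CH-]C(=O)OC.[Na+].[Li+] | intermediate
34 | methyl 3-oxo-5-[(4aS,5S,8aS)-2,5,8a-trimethyl-5-(4-methylpent-3-en-1-yl)-3,4,4a,5,6,7,8,8a-octahydronaphthalen-1-yl]pentanoate | CC(C)=CCC[C@]1(C)CCC[C@]2(C)C(CCC(=O)CC(=O)OC)=C(C)CC[C@@H]12 | intermediate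
35 | sodium (Z)-enolate of 34 | CC(C)=CCC[C@]1(C)CCC[C@]2(C)C(CC/C([O-])=C/C(=O)OC)=C(C)CC[C@@H]12.[Na+] | intermediate
36 | methyl (2Z)-3-[(diethoxyphosphoryl)oxy]-5-[(4aS,5S,8aS)-2,5,8a-trimethyl-5-(4-methylpent-3-en-1-yl)-3,4,4a,5,6,7,8,8a-octahydronaphthalen-1-yl]pent-2-enoate | CC(C)=CCC[C@]1(C)CCC[C@]2(C)C(CC/C(OP(=O)(OCC)OCC)=C/C(=O)OC)=C(C)CC[C@@H]12 | intermediate
37 | methyl (2E)-3-methyl-5-[(4aS,5S,8aS)-2,5,8a-trimethyl-5-(4-methylpent-3-en-1-yl)-3,4,4a,5,6,7,8,8a-octahydronaphthalen-1-yl]pent-2-enoate | CC(C)=CCC[C@]1(C)CCC[C@]2(C)C(CC/C(C)=C/C(=O)OC)=C(C)CC[C@@H]12 | intermediate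
38 | (2E)-3-methyl-5-[(4aS,5S,8aS)-2,5,8a-trimethyl-5-(4-methylpent-3-en-1-yl)-3,4,4a,5,6,7,8,8a-octahydronaphthalen-1-yl]pent-2-enoic acid (CNP0237483.2) | CC(C)=CCC[C@]1(C)CCC[C@]2(C)C(CC/C(C)=C/C(=O)O)=C(C)CC[C@@H]12 | target

**Count and risks**

Total step count: 21. Longest linear sequence: 21 steps (1 → 38); all other building blocks (6, 10, 14, 24, 32) are purchased.

Steps most likely to fail:

Step 9. Bond formation at the fully substituted diene terminus may be too slow for the amine salt to outrun decomposition or the uncatalysed pathway. Endo and facial control may also be incomplete, since the trans-fusing transition state has to accommodate a 1,3-diaxial contact between the C10 methyl and one ester. The fallback moves control from a catalyst to a covalently bound auxiliary and activation from an iminium ion to a chelated Lewis acid complex. It sets out from 18: Pinnick oxidation (NaClO2, NaH2PO4, 2-methylbut-2-ene, t-BuOH/H2O) should give (2E,8Z)-4,4-bis(methoxycarbonyl)-8,10-dimethyl-9-{[(triisopropylsilyl)oxy]methyl}undeca-2,8,10-trienoic acid F1. Pivaloyl chloride/Et3N converts it into the mixed pivalic anhydride F2, which acylates lithiated (S)-4-benzyloxazolidin-2-one to the N-enoyl imide F3. Me2AlCl (CH2Cl2, −30 °C → rt) should then promote the same endo cycloaddition through the chelated s-cis imide to the C6-acyl oxazolidinone cycloadduct F4; the chelate model predicts that the (S)-auxiliary exposes the same face as the catalyst. LiSEt cleaves the auxiliary to the S-ethyl thioester F5, and Fukuyama reduction (Et3SiH, Pd/C) gives aldehyde 21, where the route is rejoined.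

Step 12. Alkylation of the hindered, fully substituted enolate by an unactivated bromide may be sluggish, with elimination or proton return competing, and α-face selectivity may be incomplete. The fallback tells the two esters apart by accessibility instead of relying on an enolate face, and sets out from 22. A hindered hydride (LiAlH(O-t-Bu)3, THF, or DIBAL-H at −78 °C) should reduce the equatorial ester, which lacks the 1,3-diaxial contact with the C10 methyl, to the 4α-hydroxymethyl 4β-methyl ester F6. Dess–Martin oxidation gives the 4α-formyl ester F7, and Wittig methylenation (Ph3P=CH2, THF) the 4α-vinyl ester F8. Hydroboration with 9-BBN gives the B-alkyl borane F9, which is coupled without isolation with 1-bromo-2-methylprop-1-ene (Pd(dppf)Cl2, Cs2CO3, DMF/H2O; B-alkyl Suzuki–Miyaura) to give 26, where the route is rejoined.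

Step 15. Hydride may attack sulfur instead of the neopentyl carbon, which would return alcohol 27, or may not displace at all. The fallback removes the oxygen at the aldehyde level and sets out from 27. Dess–Martin oxidation gives the axial neopentyl aldehyde F10, and hydrazine hydrate converts it into the hydrazone F11. KOH in diethylene glycol at 200 °C (Wolff–Kishner reduction) should then reduce it through the diazenyl anion, an anionic path that does not engage the homoprenyl alkene, to 29, where the route is rejoined. Any material that loses the silyl ether under the hot alkali is alcohol 30, one step further along.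

**Further compounds**

F1 | step 9 | (2E,8Z)-4,4-bis(methoxycarbonyl)-8,10-dimethyl-9-{[(triisopropylsilyl)oxy]methyl}undeca-2,8,10-trienoic acid | OC(=O)/C=C/C(C(=O)OC)(C(=O)OC)CCC/C(C)=C(/C(C)=C)CO[Si](C(C)C)(C(C)C)C(C)C
F2 | step 9 | mixed pivalic anhydride of F1 | CC(C)(C)C(=O)OC(=O)/C=C/C(C(=O)OC)(C(=O)OC)CCC/C(C)=C(/C(C)=C)CO[Si](C(C)C)(C(C)C)C(C)C
F3 | step 9 | (4S)-4-benzyl-3-[(2E,8Z)-4,4-bis(methoxycarbonyl)-8,10-dimethyl-9-{[(triisopropylsilyl)oxy]methyl}undeca-2,8,10-trienoyl]-1,3-oxazolidin-2-one | O=C(/C=C/C(C(=O)OC)(C(=O)OC)CCC/C(C)=C(/C(C)=C)CO[Si](C(C)C)(C(C)C)C(C)C)N1[C@@H](Cc2ccccc2)COC1=O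
F4 | step 9 | trans-fused cycloadduct with the 6α-acyl (4S)-4-benzyloxazolidin-2-one in place of the formyl group of 21 | COC(=O)C1(C(=O)OC)CCC[C@]2(C)C(CO[Si](C(C)C)(C(C)C)C(C)C)=C(C)C[C@H](C(=O)N3[C@@H](Cc4ccccc4)COC3=O)[C@@H]12
F5 | step 9 | S-ethyl thioester corresponding to aldehyde 21 | COC(=O)C1(C(=O)OC)CCC[C@]2(C)C(CO[Si](C(C)C)(C(C)C)C(C)C)=C(C)C[C@H](C(=O)SCC)[C@@H]12
F6 | step 12 | 4α-hydroxymethyl 4β-methyl ester (methyl 1-(hydroxymethyl)-4a,6-dimethyl-5-{[(triisopropylsilyl)oxy]methyl}octahydronaphthalene-1-carboxylate) | OC[C@]1(C(=O)OC)CCC[C@]2(C)C(CO[Si](C(C)C)(C(C)C)C(C)C)=C(C)CC[C@@H]12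
F7 | step 12 | 4α-formyl 4β-methyl ester | O=C[C@]1(C(=O)OC)CCC[C@]2(C)C(CO[Si](C(C)C)(C(C)C)C(C)C)=C(C)CC[C@@H]12
F8 | step 12 | 4α-vinyl 4β-methyl ester | C=C[C@]1(C(=O)OC)CCC[C@]2(C)C(CO[Si](C(C)C)(C(C)C)C(C)C)=C(C)CC[C@@H]12
F9 | step 12 | B-[2-(4β-methoxycarbonyl-decalin-4α-yl)ethyl]-9-borabicyclo[3.3.1]nonane from F8 | C1CCC2CCCC1B2CC[C@]1(C(=O)OC)CCC[C@]2(C)C(CO[Si](C(C)C)(C(C)C)C(C)C)=C(C)CC[C@@H]12
F10 | step 15 | 4β-formyl compound (aldehyde of alcohol 27) | CC(C)=CCC[C@]1(C=O)CCC[C@]2(C)C(CO[Si](C(C)C)(C(C)C)C(C)C)=C(C)CC[C@@H]12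
F11 | step 15 | hydrazone of F10 | CC(C)=CCC[C@]1(/C=N/N)CCC[C@]2(C)C(CO[Si](C(C)C)(C(C)C)C(C)C)=C(C)CC[C@@H]12
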